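Numbering (clerodane-type, used throughout): ring A is C1(H2)–C2(=O)–C3(H)–C4(H)Me–C5(Me)–C10(H); ring B is C5–C6(OAc)–C7(H2)–C8(H)Me–C9–C10; C20 is the CH2 bridging C9 and C3; the side chain is C11–C12–C13(OH)(Me)–C14=C15.
Retrosynthesis: the acetate and C6 carbinol go back to a C6 ketone with C2 held as a silyl enol ether; C3–C4 and C5–C10 are then cut together (retro-[4+2]); then C6–C7 (alkyllithium plus tiglic aldehyde), the C13 carbinol/C14=C15 unit (epoxy iodide from a Sharpless epoxide), C8–C9 ([3,3] shift) and C9–C11 (Grignard addition to 3-ethoxycyclohexenone).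
Enabling feature: the bicyclo[2.2.2]octan-2-one (C1, C2, C3, C4, C5, C10, C9, C20) has its carbonyl on the two-carbon bridge C1–C2, so C1=C2(OSi) is the retron of a 2-silyloxydiene C3=C2–C1=C10 on the ring C1–C2–C3–C20–C9–C10; the C6 oxygen next to C5 is the carbonyl that activates a C4=C5 dienophile, and ring B is exactly the three-atom tether (C8, C7, C6) from the allylic sp3 carbon C9.
Forward: the ring C1–C2–C3–C20–C9–C10 is bought as 3-ethoxycyclohexenone; the C11–C14 chain is joined first, C8–C9 is made by Ireland–Claisen rearrangement, the side chain is finished as an epoxy iodide, the C4–C6 unit is joined at C7, and rings A and B then form in one intramolecular Diels–Alder step.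
Stereochemistry: one carbinol set by CBS reduction is relayed by the [3,3] shift to C9 and C8; C13 comes from Sharpless epoxidation; the cycloaddition relays C9 to C3, C4, C5 and C10 (tether plus E-alkene); C6 is set by thermodynamic (dissolving-metal) reduction.

Key step: step 12

Remark: compounds 1, 2 and 18 are taken as commercial; all other stereochemical statements are predictions from the models named in each step.

Step 1
Reactants: 1 3-ethoxycyclohex-2-en-1-one; 2 (4-bromobut-1-yn-1-yl)trimethylsilane
Product: 5 3-[4-(trimethylsilyl)but-3-yn-1-yl]cyclohex-2-en-1-one, via Grignard reagent 3 (not isolated), via 1,2-adduct 4 (not isolated)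
Conditions: Mg, THF, 40 °C (on 2); then 1, THF, 0 °C to rt; then 1 M HCl, rt
Reagents that add atoms: water, O
Why: Stork–Danheiser sequence: the Grignard reagent adds 1,2 to the vinylogous ester and acid hydrolysis with loss of ethanol and water unmasks the transposed 3-alkyl enone, so C9 is joined to C11 without any stereocentre.

Step 2
Reactants: 5 3-[4-(trimethylsilyl)but-3-yn-1-yl]cyclohex-2-en-1-one
Product: 6 (1S)-3-[4-(trimethylsilyl)but-3-yn-1-yl]cyclohex-2-en-1-ol
Conditions: (R)-2-methyl-CBS-oxazaborolidine (10 mol%), catecholborane, toluene, −78 °C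
Reagents that add atoms: none
Why: Corey–Bakshi–Shibata reduction, in which the substituted alkene arm acts as the large group, so the (R)-catalyst should deliver hydride to the face that gives the (S)-allylic alcohol; this is the one stereocentre of the carbocyclic core set by catalysis.

Step 3
Reactants: 6 (1S)-3-[4-(trimethylsilyl)but-3-yn-1-yl]cyclohex-2-en-1-ol
Product: 7 (1S)-3-[4-(trimethylsilyl)but-3-yn-1-yl]cyclohex-2-en-1-yl propanoate
Conditions: (EtCO)2O, Et3N, DMAP (cat.), CH2Cl2, 0 °C to rt
Reagents that add atoms: propanoic anhydride, CCC(=O)OC(=O)CC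
Why: DMAP-catalysed acylation of a secondary allylic alcohol, with no change at the carbinol centre.

Step 4
Reactants: 7 (1S)-3-[4-(trimethylsilyl)but-3-yn-1-yl]cyclohex-2-en-1-yl propanoate
Product: 10 (2S)-2-[(1S)-1-(but-3-yn-1-yl)cyclohex-2-en-1-yl]propanoic acid, via silyl ketene acetal 8 (not isolated), via silyl ester 9 (not isolated)
Conditions: LiN(iPr)2, THF, −78 °C; Me3SiCl/Et3N, −78 °C to rt, then 50 °C; then 1 M NaOH, MeOH, rt; then 1 M HCl
Reagents that add atoms: none
Why: Ireland–Claisen rearrangement: kinetic enolisation in THF places the methyl cis to the allylic oxygen, and the suprafacial [3,3] shift through a chair-like transition state (the boat would force this methyl over the ring CH2) should transfer the carbinol configuration to quaternary C9 and set C8 relative to it, while the basic work-up frees the acid and the terminal alkyne.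

Step 5
Reactants: 10 (2S)-2-[(1S)-1-(but-3-yn-1-yl)cyclohex-2-en-1-yl]propanoic acid
Product: 11 (2S)-2-[(1S)-1-(but-3-yn-1-yl)cyclohex-2-en-1-yl]propan-1-ol
Conditions: LiAlH4, THF, 0 °C to reflux
Reagents that add atoms: none
Why: Hydride reduction of the carboxylic acid to the primary alcohol (the future C7) without touching C8, the ring alkene or the alkyne.

Step 6
Reactants: 11 (2S)-2-[(1S)-1-(but-3-yn-1-yl)cyclohex-2-en-1-yl]propan-1-ol
Product: 13 (2E)-5-[(1S)-1-[(2S)-1-hydroxypropan-2-yl]cyclohex-2-en-1-yl]-3-methylpent-2-en-1-ol, via alkenylalane 12 (not isolated)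
Conditions: Me3Al (excess), Cp2ZrCl2 (25 mol%), CH2Cl2, 0 °C to rt; then n-BuLi, hexane/THF, −78 °C; (CH2O)n, rt
Reagents that add atoms: trimethylaluminium, C[Al](C)C; formaldehyde (as paraformaldehyde), C=O
Why: Negishi zirconium-catalysed carboalumination adds methyl and aluminium syn across the terminal alkyne with methyl on the internal carbon, and hydroxymethylation of the alkenylalanate with formaldehyde should give the E-trisubstituted allylic alcohol with retention of alkene geometry.

Step 7
Reactants: 13 (2E)-5-[(1S)-1-[(2S)-1-hydroxypropan-2-yl]cyclohex-2-en-1-yl]-3-methylpent-2-en-1-ol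
Product: 14 [(2S,3S)-3-[2-[(1S)-1-[(2S)-1-hydroxypropan-2-yl]cyclohex-2-en-1-yl]ethyl]-3-methyloxiran-2-yl]methanol
Conditions: Ti(OiPr)4 (20 mol%), L-(+)-diethyl tartrate (24 mol%), t-BuOOH, 4 Å molecular sieves, CH2Cl2, −20 °C
Reagents that add atoms: tert-butyl hydroperoxide, CC(C)(C)OO
Why: Sharpless asymmetric epoxidation: with L-(+)-diethyl tartrate the reagent should epoxidise only the allylic alcohol and from the face that gives the (2S,3S)-epoxy alcohol, which fixes the future C13 by reagent control.

Step 8
Reactants: 14 [(2S,3S)-3-[2-[(1S)-1-[(2S)-1-hydroxypropan-2-yl]cyclohex-2-en-1-yl]ethyl]-3-methyloxiran-2-yl]methanol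
Product: 15 (2R,3S)-2-(iodomethyl)-3-[2-[(1S)-1-[(2S)-1-iodopropan-2-yl]cyclohex-2-en-1-yl]ethyl]-3-methyloxirane
Conditions: I2, PPh3, imidazole, CH2Cl2, 0 °C to rt
Reagents that add atoms: iodine, II
Why: Appel-type iodination converts both primary alcohols into iodides by SN2 displacement at CH2, leaving the epoxide and all stereocentres untouched.

Step 9
Reactants: 15 (2R,3S)-2-(iodomethyl)-3-[2-[(1S)-1-[(2S)-1-iodopropan-2-yl]cyclohex-2-en-1-yl]ethyl]-3-methyloxirane
Product: 16 (4R)-4-[2-[(2S,3R)-3-(iodomethyl)-2-methyloxiran-2-yl]ethyl]-4-[(2S)-1-iodopropan-2-yl]cyclohex-2-en-1-one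
Conditions: CrO3, 3,5-dimethylpyrazole, CH2Cl2, −20 °C
Reagents that add atoms: chromium trioxide, O=[Cr](=O)=O
Why: Allylic C–H oxidation with the CrO3–3,5-dimethylpyrazole complex at the only allylic methylene of the ring (C2; the other allylic carbon C9 is quaternary) should give the 4,4-disubstituted cyclohexenone.

Step 10
Reactants: 16 (4R)-4-[2-[(2S,3R)-3-(iodomethyl)-2-methyloxiran-2-yl]ethyl]-4-[(2S)-1-iodopropan-2-yl]cyclohex-2-en-1-one
Product: 17 triethyl[[(4R)-4-[2-[(2S,3R)-3-(iodomethyl)-2-methyloxiran-2-yl]ethyl]-4-[(2S)-1-iodopropan-2-yl]cyclohexa-1,5-dien-1-yl]oxy]silane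
Conditions: LiN(iPr)2, Et3SiCl (in situ quench), THF, −78 °C
Reagents that add atoms: chlorotriethylsilane, CC[Si](Cl)(CC)CC
Why: Kinetic deprotonation at C3 with in situ silylation gives the cross-conjugated 2-silyloxydiene; at this stage the future tether has no carbonyl, so no other enolate can form, and trapping at −78 °C should outrun alkylation of the enolate by the iodides.

Step 11
Reactants: 17 triethylsilyl dienol ether of 16; 18 (2E)-2-methylbut-2-enal
Product: 20 (3S)-5-[(1S)-1-[(2R,5E)-4-hydroxy-5-methylhept-5-en-2-yl]-4-(triethylsilyloxy)cyclohexa-2,4-dien-1-yl]-3-methylpent-1-en-3-ol (C6 carbinol as a mixture of epimers), via dilithio species 19 (not isolated)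
Conditions: t-BuLi (4.4 equiv), Et2O/pentane, −78 °C; then 18, −78 °C; pH 7 buffer
Reagents that add atoms: none
Why: Two iodine–lithium exchanges: the 2,3-epoxy iodide should open at once by β-elimination to the C13 tertiary allylic alkoxide with retention at C13, and the primary alkyllithium adds 1,2 to tiglic aldehyde to form the C6–C7 bond; the new C6 carbinol forms without control and is oxidised in step 12.

Step 12
Reactants: 20 dienol ether diol (C6 carbinol epimers)
Product: 22 tricyclic C6 ketone with C1=C2 triethylsilyl enol ether and free C13 alcohol (C3; C4; C5; C8; C9; C10; C13 as in the target), via tigloyl ketone 21 (not isolated)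
Conditions: MnO2, CH2Cl2, rt; filtration; then toluene, BHT (cat.), Et3N (cat.), 110 °C
Reagents that add atoms: none
Why: Oxidation of the allylic alcohol by MnO2 arms the dienophile, and on heating the 2-silyloxy-1,3-diene (C3=C2–C1=C10) and the tethered enone C4=C5 should combine in a concerted, asynchronous intramolecular Diels–Alder reaction of normal electron demand, in which the electron-rich diene terminus C3 bonds to the enone β-carbon C4 and C10 bonds to the α-carbon C5. The closest known reaction type is the intramolecular Diels–Alder reaction of cyclohexenone-derived 2-silyloxydienes that carry the dienophile on the allylic sp3 carbon (the pericyclic counterpart of the intramolecular double Michael reaction), which is an established entry to bicyclo[2.2.2]octanes in terpenoid synthesis. The event closes ring B in the fused mode (C5–C10 bond, six-membered, through the three-atom tether C8–C7–C6) and the bridged bicyclo[2.2.2]octene (C3–C4 bond, formally an eight-membered closure completed within the same cycloaddition). C10, C3 and C5 are fixed by the tether, which reaches only the diene face syn to C8 and holds the C6 carbonyl away from the new C1=C2 bridge, whereas C4 follows from suprafacial addition to the E-alkene, which keeps the C4 and C5 methyl groups cis. The step needs chemoselectivity (enone against the vinyl carbinol that hangs from C9 on the other face by an equally long chain) and regioselectivity (C3–C4/C10–C5 against the crossed pairing), and both are secured by the ketone: it lowers the LUMO of C4=C5 only and puts the large coefficient on C4 to match the nucleophilic C3, while the crossed mode would need a seven-membered bridged tether. The silyl enol ether that emerges keeps the C2 carbonyl masked for step 13.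

Step 13
Reactants: 22 tricyclic C6 ketone silyl enol ether
Product: 23 tricyclic C6 equatorial alcohol (C6 as in the target) with C1=C2 triethylsilyl enol ether and free C13 alcohol
Conditions: Li, NH3(l), THF, t-BuOH, −78 °C; then NH4Cl
Reagents that add atoms: none
Why: Dissolving-metal ketone reduction, which goes through the ketyl radical anion and is expected to give the thermodynamically preferred equatorial C6 alcohol (trans to the C5 methyl and clear of the axial C8 methyl), whereas hydride reagents would be steered by that methyl to the other epimer.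

Step 14
Reactants: 23 tricyclic C6 alcohol silyl enol ether
Product: 24 C6 acetate with C1=C2 triethylsilyl enol ether and free C13 alcohol
Conditions: Ac2O, pyridine, rt
Reagents that add atoms: acetic anhydride, CC(=O)OC(C)=O
Why: Acetylation with Ac2O/pyridine without DMAP should acylate the secondary C6 alcohol and leave the tertiary allylic C13 alcohol and the silyl enol ether untouched.

Step 15
Reactants: 24 C6 acetate silyl enol ether
Product: 25 CNP0281208.1 (target)
Conditions: Bu4NF, AcOH, THF, 0 °C
Reagents that add atoms: none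
Why: Buffered fluoride cleaves the Si–O bond and protonation at C1 releases the C2 ketone under conditions that spare the acetate and the tertiary allylic alcohol.

Compound list
1 | 3-ethoxycyclohex-2-en-1-one | CCOC1=CC(=O)CCC1 | starting material
2 | (4-bromobut-1-yn-1-yl)trimethylsilane | C[Si](C)(C)C#CCCBr | starting material
3 | [4-(trimethylsilyl)but-3-yn-1-yl]magnesium bromide | C[Si](C)(C)C#CCC[Mg]Br | intermediate
4 | bromomagnesium 3-ethoxy-1-[4-(trimethylsilyl)but-3-yn-1-yl]cyclohex-2-en-1-olate (racemic 1,2-adduct) | CCOC1=CC(O[Mg]Br)(CCC#C[Si](C)(C)C)CCC1 | intermediate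
5 | 3-[4-(trimethylsilyl)but-3-yn-1-yl]cyclohex-2-en-1-one | C[Si](C)(C)C#CCCC1=CC(=O)CCC1 | intermediate
6 | (1S)-3-[4-(trimethylsilyl)but-3-yn-1-yl]cyclohex-2-en-1-ol | O[C@H]1CCCC(CCC#C[Si](C)(C)C)=C1 | intermediate
7 | (1S)-3-[4-(trimethylsilyl)but-3-yn-1-yl]cyclohex-2-en-1-yl propanoate | CCC(=O)O[C@H]1CCCC(CCC#C[Si](C)(C)C)=C1 | intermediate
8 | O-trimethylsilyl ketene acetal of 7 (methyl cis to the allylic oxygen) | C/C=C(/O[Si](C)(C)C)O[C@H]1CCCC(CCC#C[Si](C)(C)C)=C1 | intermediate
9 | trimethylsilyl (2S)-2-[(1S)-1-[4-(trimethylsilyl)but-3-yn-1-yl]cyclohex-2-en-1-yl]propanoate | C[Si](C)(C)C#CCC[C@]1(CCCC=C1)[C@H](C)C(=O)O[Si](C)(C)C | intermediate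
10 | (2S)-2-[(1S)-1-(but-3-yn-1-yl)cyclohex-2-en-1-yl]propanoic acid | C#CCC[C@]1(CCCC=C1)[C@H](C)C(=O)O | intermediate
11 | (2S)-2-[(1S)-1-(but-3-yn-1-yl)cyclohex-2-en-1-yl]propan-1-ol | C#CCC[C@]1(CCCC=C1)[C@H](C)CO | intermediate
12 | (E)-alkenyl(dimethyl)alane from 11 (aluminium cis to the new methyl; alcohol as its dimethylaluminium alkoxide) | C[Al](C)/C=C(\C)CC[C@]1(CCCC=C1)[C@H](C)CO[Al](C)C | intermediate
13 | (2E)-5-[(1S)-1-[(2S)-1-hydroxypropan-2-yl]cyclohex-2-en-1-yl]-3-methylpent-2-en-1-ol | OC/C=C(\C)CC[C@]1(CCCC=C1)[C@H](C)CO | intermediate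
14 | [(2S,3S)-3-[2-[(1S)-1-[(2S)-1-hydroxypropan-2-yl]cyclohex-2-en-1-yl]ethyl]-3-methyloxiran-2-yl]methanol | OC[C@@H]1O[C@@]1(C)CC[C@]2(CCCC=C2)[C@H](C)CO | intermediate
15 | (2R,3S)-2-(iodomethyl)-3-[2-[(1S)-1-[(2S)-1-iodopropan-2-yl]cyclohex-2-en-1-yl]ethyl]-3-methyloxirane | IC[C@@H]1O[C@@]1(C)CC[C@]2(CCCC=C2)[C@H](C)CI | intermediate
16 | (4R)-4-[2-[(2S,3R)-3-(iodomethyl)-2-methyloxiran-2-yl]ethyl]-4-[(2S)-1-iodopropan-2-yl]cyclohex-2-en-1-one | IC[C@@H]1O[C@@]1(C)CC[C@]2(CCC(=O)C=C2)[C@H](C)CI | intermediate
17 | triethyl[[(4R)-4-[2-[(2S,3R)-3-(iodomethyl)-2-methyloxiran-2-yl]ethyl]-4-[(2S)-1-iodopropan-2-yl]cyclohexa-1,5-dien-1-yl]oxy]silane | IC[C@@H]1O[C@@]1(C)CC[C@]2(CC=C(O[Si](CC)(CC)CC)C=C2)[C@H](C)CI | intermediate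
18 | (2E)-2-methylbut-2-enal (tiglic aldehyde) | C/C=C(\C)C=O | starting material
19 | C13 lithium alkoxide and C7 alkyllithium formed from 17 (dienol ether intact) | C=C[C@@](C)(O[Li])CC[C@]1(CC=C(O[Si](CC)(CC)CC)C=C1)[C@H](C)C[Li] | intermediate
20 | (3S)-5-[(1S)-1-[(2R,5E)-4-hydroxy-5-methylhept-5-en-2-yl]-4-(triethylsilyloxy)cyclohexa-2,4-dien-1-yl]-3-methylpent-1-en-3-ol (C6 carbinol epimers) | C=C[C@@](C)(O)CC[C@]1(CC=C(O[Si](CC)(CC)CC)C=C1)[C@H](C)CC(O)/C(C)=C/C | intermediate
21 | (2E,6R)-6-[(1S)-1-[(3S)-3-hydroxy-3-methylpent-4-en-1-yl]-4-(triethylsilyloxy)cyclohexa-2,4-dien-1-yl]-3-methylhept-2-en-4-one | C=C[C@@](C)(O)CC[C@]1(CC=C(O[Si](CC)(CC)CC)C=C1)[C@H](C)CC(=O)/C(C)=C/C | intermediate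
22 | tricyclic cycloadduct: target skeleton with C6 ketone, C1=C2 triethylsilyl enol ether and free C13 alcohol | C=C[C@@](C)(O)CC[C@@]12C[C@H]3C(O[Si](CC)(CC)CC)=C[C@@H]1[C@](C)([C@@H]3C)C(=O)C[C@H]2C | intermediate
23 | C6 equatorial alcohol of 22 (C6 as in the target) | C=C[C@@](C)(O)CC[C@@]12C[C@H]3C(O[Si](CC)(CC)CC)=C[C@@H]1[C@](C)([C@@H]3C)[C@H](O)C[C@H]2C | intermediate
24 | C6 acetate of 23 (C1=C2 triethylsilyl enol ether retained) | C=C[C@@](C)(O)CC[C@@]12C[C@H]3C(O[Si](CC)(CC)CC)=C[C@@H]1[C@](C)([C@@H]3C)[C@H](OC(C)=O)C[C@H]2C | intermediate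
25 | CNP0281208.1: 2-oxo-13-hydroxy tricycle with C6 acetate (bicyclo[2.2.2]octan-2-one C1–C5/C10/C9/C20 fused to ring B) | C=C[C@@](C)(O)CC[C@@]12C[C@H]3C(=O)C[C@@H]1[C@](C)([C@@H]3C)[C@H](OC(C)=O)C[C@H]2C | target

Total step count: 15. Longest linear sequence: 15 steps (1 and 2 to 25; 18 enters at step 11).

Steps most likely to fail

Step 4. The risk is loss of diastereocontrol at C8 if chair and boat transition states compete or the enolate geometry erodes. The fallback sets out from allylic alcohol 6. A Johnson orthoester Claisen rearrangement (MeC(OEt)3, cat. EtCO2H, 140 °C) transfers the carbinol configuration to C9 alone and should give ethyl ester F1. LiOH in aqueous MeOH then cleaves the ester and the alkynyl silane to give acid F2. Activation with t-BuCOCl/Et3N gives mixed pivalic anhydride F3, which acylates lithiated (4S)-4-benzyl-1,3-oxazolidin-2-one to give imide F4. Auxiliary-controlled methylation (NaN(SiMe3)2, MeI, THF, −78 °C) sets C8 by reagent control in methylated imide F5. LiBH4 reduction removes the auxiliary and comes back to the route at alcohol 11.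

Step 12. The risk is that the congested C5–C10/C3–C4 bond formation is too slow thermally, so that the dienol ether isomerises or hydrolyses before it cyclises. The fallback sets out from 20. After the same MnO2 oxidation to 21, the silyl group is removed (Bu4NF, AcOH, THF) to give enedione F6. LiN(SiMe3)2 (2.1 equiv, THF, −78 °C to 0 °C) then drives an anionic intramolecular double Michael reaction under proton-transfer equilibration, which should end at dilithium alkoxide enolate F7 (enolate at C1=C2). Et3SiCl at −78 °C silylates the enolate oxygen and comes back to the route at 22.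

Step 13. The risk is the wrong outcome at C6, or cleavage of the silyl enol ether followed by over-reduction at C2, under electron-transfer conditions. The fallback sets out from 22. LiBH(s-Bu)3 (THF, −78 °C) attacks from the face away from the axial C8 methyl and should give axial C6 alcohol F8. Equilibration of this carbinol by reversible hydride transfer (Al(OiPr)3, acetone (cat.), toluene/i-PrOH, 80 °C; Meerwein–Ponndorf–Verley/Oppenauer conditions) then moves it to the equatorial epimer and comes back to the route at 23.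

Further compounds
F1 | step 4 | ethyl 2-[1-[4-(trimethylsilyl)but-3-yn-1-yl]cyclohex-2-en-1-yl]acetate (C9 as in 10) | C[Si](C)(C)C#CCC[C@]1(CCCC=C1)CC(=O)OCC
F2 | step 4 | 2-[1-(but-3-yn-1-yl)cyclohex-2-en-1-yl]acetic acid (C9 as in 10) | C#CCC[C@]1(CCCC=C1)CC(=O)O
F3 | step 4 | mixed anhydride of F2 with 2,2-dimethylpropanoic acid | C#CCC[C@]1(CCCC=C1)CC(=O)OC(=O)C(C)(C)C
F4 | step 4 | (4S)-4-benzyl-3-[2-[1-(but-3-yn-1-yl)cyclohex-2-en-1-yl]acetyl]-1,3-oxazolidin-2-one | C#CCC[C@]1(CCCC=C1)CC(=O)N2[C@@H](Cc3ccccc3)COC2=O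
F5 | step 4 | (4S)-4-benzyl-3-[(2S)-2-[(1S)-1-(but-3-yn-1-yl)cyclohex-2-en-1-yl]propanoyl]-1,3-oxazolidin-2-one | C#CCC[C@]1(CCCC=C1)[C@H](C)C(=O)N2[C@@H](Cc3ccccc3)COC2=O
F6 | step 12 | 4-[(3S)-3-hydroxy-3-methylpent-4-en-1-yl]-4-[(2R,5E)-5-methyl-4-oxohept-5-en-2-yl]cyclohex-2-en-1-one (C9 as in 21) | C=C[C@@](C)(O)CC[C@]1(CCC(=O)C=C1)[C@H](C)CC(=O)/C(C)=C/C
F7 | step 12 | dilithium C13 alkoxide C1=C2 enolate of the tricyclic 2,6-dione | C=C[C@@](C)(O[Li])CC[C@@]12C[C@H]3C(O[Li])=C[C@@H]1[C@](C)([C@@H]3C)C(=O)C[C@H]2C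
F8 | step 13 | axial C6 alcohol (C6 epimer of 23) | C=C[C@@](C)(O)CC[C@@]12C[C@H]3C(O[Si](CC)(CC)CC)=C[C@@H]1[C@](C)([C@@H]3C)[C@@H](O)C[C@H]2C
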